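**Plan**
- Cuts: C5=C6 (ring-closing metathesis), C9–C10 (chromium allylation joining two halves), C2–C3 and the carbocycle bonds C1–C10/C13–C14 (alkylzinc addition, Diels–Alder), the O-acyl groups, and C8–C17 of the lactone.
- Forward: the γ-lactone ring (O7, C19, C17, C8, C7) is closed first on a C6–C9 chain from D-isoascorbic acid; the six-membered ring is made separately; the halves are joined at C9–C10; the ten-membered ring closes last.
- Enabling feature: C8 is a fully substituted carbinol carbon β to the lactone carbonyl C19. A diazoacetate on O7 therefore holds its carbene carbon C17 five atoms from the C8–H bond, which the ring oxygen O8 (dioxolane O8/O9) makes hydridic; insertion forms C8–C17 and the lactone with retention.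
- Stereochemistry: C7 and C8 from D-isoascorbic acid; C17 and C11 by kinetic protonation; C1 by a TADDOL-catalysed Diels–Alder; C2 by ligand-controlled alkylzinc addition.
- C9 and C10 from the chair transition state of the allylation on the ring face anti to the C2 chain; C12 by Luche reduction then Mitsunobu inversion; 5Z from the ring.

Key step: step 5

Remark: briarane numbering is used (C1 quaternary ring carbon, C2–C9 along the ten-membered ring, C10–C14 the rest of the cyclohexene, C15/C16/C18/C20 the methyls on C1/C5/C17/C11, C17 and C19 the lactone carbons; Ox is the oxygen on Cx).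

**Route**

Step 1
Reactants: 1 D-isoascorbic acid; 2 2,2-dimethoxypropane
Product: 3 5,6-O-isopropylidene-D-isoascorbic acid
Conditions: TsOH (cat.), acetone, 20 °C
Reagents that add atoms: none
Why: Acid-catalysed transketalisation takes the terminal 5,6-diol into a dioxolane, the standard acetonide protection of ascorbic acids, and touches no stereocentre.

Step 2
Reactants: 3 5,6-O-isopropylidene-D-isoascorbic acid
Product: 5 methyl 3,4-O-isopropylidene-D-erythronate, via potassium 3,4-O-isopropylidene-D-erythronate 4 (not isolated)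
Conditions: 30 % H2O2, K2CO3, H2O, 0→20 °C; evaporate; MeI, MeCN, reflux
Reagents that add atoms: hydrogen peroxide OO; iodomethane CI
Why: Alkaline peroxide cleaves the enediol C2–C3 bond of the ascorbate to oxalate and the four-carbon aldonate (oxidative cleavage), the carboxylate is then O-methylated, and C4/C5 of 3 become C7/C8 unchanged.

Step 3
Reactants: 5 methyl 3,4-O-isopropylidene-D-erythronate; 6 bromoacetyl bromide
Product: 7 methyl 2-O-(bromoacetyl)-3,4-O-isopropylidene-D-erythronate
Conditions: NaHCO3, MeCN, 0 °C
Reagents that add atoms: none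
Why: Acylation of the free secondary alcohol O7 by an acid bromide under mild base (esterification).

Step 4
Reactants: 7 methyl 2-O-(bromoacetyl)-3,4-O-isopropylidene-D-erythronate
Product: 8 methyl 2-O-(diazoacetyl)-3,4-O-isopropylidene-D-erythronate
Conditions: TsNHNHTs, DBU, THF, 0 °C
Reagents that add atoms: N,N'-ditosylhydrazine Cc1ccc(cc1)S(=O)(=O)NNS(=O)(=O)c1ccc(C)cc1
Why: Fukuyama diazoacetate synthesis, in which the bromoacetate N-alkylates the ditosylhydrazine and two sulfinates are eliminated; short contact at 0 °C should spare the C7 stereocentre.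

Step 5
Reactants: 8 methyl 2-O-(diazoacetyl)-3,4-O-isopropylidene-D-erythronate
Product: 9 spiro lactone ester (methyl 2,2-dimethyl-8-oxo-1,3,7-trioxaspiro[4.4]nonane-6-carboxylate; dioxolane oxygen O8 cis to the ester on the lactone ring)
Conditions: Rh2(cap)4 (1 mol %), CH2Cl2, reflux, 8 added over 8 h
Reagents that add atoms: none
Why: Dirhodium caprolactamate expels N2 from the diazoacetate on O7, and the electrophilic carbenoid at C17 inserts into the C8–H bond through a concerted three-centre, hydride-transfer-like transition state, so C8–C17 forms with retention at C8. The closest known reaction type is the dirhodium carboxamidate-catalysed 1,5 C–H insertion of alkyl diazoacetates next to ether oxygen, which gives γ-butyrolactones. The ring closes as a five-membered lactone (C17, C19, O7, C7, C8) spiro to the dioxolane, while the four-membered (C7–H) and six-membered (C9–H2) closures are disfavoured by ring size. The new fully substituted stereocentre C8 takes its configuration from C3 of the D-erythronate, because insertion is front-side. The step needs site selectivity for C8–H over C9–H2, the acetonide methyls and the dioxolane oxygens; this should be secured because C8–H is the only tertiary, oxygen-activated C–H at the 1,5 distance, C6 carries no hydrogen, and the electron-rich carboxamidate ligands temper the carbenoid. Slow addition keeps the diazo ester dilute and suppresses carbene dimers.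

Step 6
Reactants: 9 spiro lactone ester
Product: 10 hydroxymethyl spiro lactone (6-(hydroxymethyl)-2,2-dimethyl-1,3,7-trioxaspiro[4.4]nonan-8-one)
Conditions: NaBH4, MeOH–THF, −20→0 °C
Reagents that add atoms: none
Why: Chemoselective borohydride reduction, since the methyl ester activated by its α-acyloxy oxygen should be reduced faster than the γ-lactone, as in the known reduction of γ-butyrolactone-γ-carboxylates to hydroxymethyl lactones.

Step 7
Reactants: 10 hydroxymethyl spiro lactone
Product: 11 spiro lactone aldehyde (2,2-dimethyl-8-oxo-1,3,7-trioxaspiro[4.4]nonane-6-carbaldehyde)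
Conditions: Dess–Martin periodinane, NaHCO3, CH2Cl2, 0→20 °C
Reagents that add atoms: none
Why: Dess–Martin oxidation under buffered, non-basic conditions should leave the α-stereocentre C7 and the β-alkoxy group intact.

Step 8
Reactants: 11 spiro lactone aldehyde
Product: 12 vinyl spiro lactone (2,2-dimethyl-6-vinyl-1,3,7-trioxaspiro[4.4]nonan-8-one)
Conditions: Ph3PCH3Br, KHMDS, THF, −78→0 °C
Reagents that add atoms: methyltriphenylphosphonium bromide C[P+](c1ccccc1)(c1ccccc1)c1ccccc1.[Br-]
Why: Wittig methylenation with the pre-formed ylide at low temperature, as practised on α,β-dialkoxy aldehydes such as glyceraldehyde acetonide, should not epimerise C7.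

Step 9
Reactants: 12 vinyl spiro lactone
Product: 14 17-epi methyl lactone (2,2,9-trimethyl-6-vinyl-1,3,7-trioxaspiro[4.4]nonan-8-one; C17 methyl trans to the vinyl group and to O8), via lithium enolate of vinyl lactone 13 (not isolated)
Conditions: LDA, THF, −78 °C; MeI, −78→−40 °C
Reagents that add atoms: iodomethane CI
Why: Lithium enolate alkylation of a γ-butyrolactone; at −78 °C the β-alkoxy enolate should alkylate before it eliminates, and iodomethane is expected to enter trans to the C7 vinyl group and to O8, giving the C17 epimer that step 10 corrects.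

Step 10
Reactants: 14 17-epi methyl lactone
Product: 16 methyl lactone (C17 methyl cis to the vinyl group and to O8), via lithium enolate of methyl lactone 15 (not isolated)
Conditions: LDA, THF, −78 °C; 2,6-di-tert-butyl-4-methylphenol, −78 °C; aq NH4Cl
Reagents that add atoms: none
Why: Kinetic protonation of the lactone enolate, in which the bulky phenol should deliver the proton to the face trans to the vinyl group and O8 so the methyl ends cis to them as in the target; both C17 epimers converge on the same enolate.

Step 11
Reactants: 16 methyl lactone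
Product: 17 lactone diol (4-hydroxy-4-(hydroxymethyl)-3-methyl-5-vinyldihydrofuran-2(3H)-one; 3-methyl, 4-hydroxy and 5-vinyl cis)
Conditions: AcOH–H2O (4:1), 45 °C
Reagents that add atoms: none
Why: Acid-catalysed ketal hydrolysis frees O8 and O9 without touching the lactone or the vinyl group.

Step 12
Reactants: 17 lactone diol
Product: 18 bis(triethylsilyl) ether of 17
Conditions: TESOTf, 2,6-lutidine, CH2Cl2, −78→0 °C
Reagents that add atoms: triethylsilyl trifluoromethanesulfonate CC[Si](CC)(CC)OS(=O)(=O)C(F)(F)F
Why: Silyl triflate silylation caps both the primary alcohol and the hindered tertiary alcohol O8.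

Step 13
Reactants: 18 bis(triethylsilyl) ether
Product: 19 lactone aldehyde (4-methyl-5-oxo-3-(triethylsilyloxy)-2-vinyltetrahydrofuran-3-carbaldehyde; C9 aldehyde, O8 silylated)
Conditions: (COCl)2, DMSO, CH2Cl2, −78→−30 °C; Et3N
Reagents that add atoms: none
Why: Direct Swern oxidation of a primary triethylsilyl ether, which activated DMSO cleaves and oxidises while the tertiary silyl ether stays; C8 bears no hydrogen, so the aldehyde cannot epimerise.

Step 14
Reactants: 20 (E)-3-(tert-butyldimethylsilyloxy)-N,N-dimethylbuta-1,3-dien-1-amine; 21 methacrolein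
Product: 23 (S)-1-methyl-4-oxocyclohex-2-ene-1-carbaldehyde, via aminosiloxy cycloadduct 22 (not isolated)
Conditions: 1-naphthyl-TADDOL (20 mol %, antipode chosen for the S product), toluene, −78 °C; HF (aq), MeCN, 0 °C
Reagents that add atoms: none
Why: Hydrogen-bond-catalysed Diels–Alder of an aminosiloxy diene with an α-substituted acrolein, in which the TADDOL shields one face of the activated aldehyde and sets quaternary C1; HF then unmasks the enone by desilylation and β-elimination of dimethylamine.

Step 15
Reactants: 23 (S)-1-methyl-4-oxocyclohex-2-ene-1-carbaldehyde; 24 4-bromo-2-methylbut-1-ene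
Product: 27 (S)-4-[(R)-1-hydroxy-4-methylpent-4-enyl]-4-methylcyclohex-2-enone, via 3-methylbut-3-enylmagnesium bromide 25 (not isolated), via bis(3-methylbut-3-enyl)zinc 26 (not isolated)
Conditions: 24, Mg, Et2O; ZnCl2 (0.5 equiv), dioxane; Ti(OiPr)4, (1S,2S)-1,2-bis(trifluoromethanesulfonamido)cyclohexane (8 mol %), toluene, −20 °C
Reagents that add atoms: none
Why: Titanium bis(sulfonamide)-catalysed addition of a dialkylzinc to an aldehyde sets C2 under ligand control (the S,S ligand is expected to give the R carbinol by analogy with simple aldehydes), and the enone is inert to dialkylzinc without copper.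

Step 16
Reactants: 27 (S)-4-[(R)-1-hydroxy-4-methylpent-4-enyl]-4-methylcyclohex-2-enone
Product: 28 enone acetate ((R)-4-methyl-1-[(S)-1-methyl-4-oxocyclohex-2-enyl]pent-4-enyl acetate)
Conditions: Ac2O, DMAP, Et3N, CH2Cl2, 20 °C
Reagents that add atoms: acetic anhydride CC(=O)OC(C)=O
Why: DMAP-catalysed acetylation installs the C2 acetate of the target early and blocks retro-aldol loss of the side chain.

Step 17
Reactants: 28 enone acetate
Product: 29 hydroxymethyl enone (28 with CH2OH, the future C20, on the α-carbon C11 of the enone)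
Conditions: HCHO (37 % aq), DMAP, THF–H2O, 20 °C
Reagents that add atoms: formaldehyde C=O
Why: Morita–Baylis–Hillman hydroxymethylation of a cyclic enone functionalises C11 of the only enone arm, which keeps C1 stereogenic before the second ring double bond is made.

Step 18
Reactants: 29 hydroxymethyl enone
Product: 31 hydroxymethyl dienone (2-(hydroxymethyl)cyclohexa-2,5-dienone; C1 and C2 as in 27), via bis(trimethylsilyl) dienol ether 30 (not isolated)
Conditions: TMSOTf, Et3N, CH2Cl2, 0 °C; Pd(OAc)2, MeCN, 20 °C; citric acid, MeOH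
Reagents that add atoms: none
Why: Soft enolisation can only remove a C13 proton and gives the cross-conjugated 2-silyloxy diene, Saegusa–Ito oxidation then introduces C13=C14, and mild acid frees the primary alcohol.

Step 19
Reactants: 31 hydroxymethyl dienone
Product: 32 bromomethyl dienone (2-(bromomethyl)cyclohexa-2,5-dienone; C1 and C2 as in 27)
Conditions: CBr4, PPh3, CH2Cl2, 0 °C
Reagents that add atoms: carbon tetrabromide BrC(Br)(Br)Br
Why: Appel bromination of the primary allylic alcohol under neutral conditions.

Step 20
Reactants: 19 lactone aldehyde; 32 bromomethyl dienone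
Product: 33 5,6-seco-briarane alcohol (C9–OH, C11=C20 exocyclic methylene, 12-ketone, 13-ene, 2-acetate, 8-O-TES, vinyl on C7 and isopropenyl terminus at C5)
Conditions: CrCl2, THF, 0→20 °C
Reagents that add atoms: none
Why: Nozaki–Hiyama allylation, in which the allylchromium(III) reagent should add to the aldehyde only (not to lactone, esters or ketone) through its γ-carbon C10 in a chair transition state with the aldehyde substituent equatorial; because the ring holds C1 trans to C20 this gives O9 anti to C1, and approach on the dienone face that carries the C1 methyl rather than the branched C2 chain sets C9 and C10 as in the target.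

Step 21
Reactants: 33 5,6-seco-briarane alcohol
Product: 34 seco C9 acetate (33 with O9 acetylated)
Conditions: Ac2O, DMAP, pyridine, CH2Cl2, 20 °C
Reagents that add atoms: acetic anhydride CC(=O)OC(C)=O
Why: DMAP-catalysed acetylation of the hindered secondary alcohol installs the C9 acetate and prevents hemiketal formation with the C12 ketone.

Step 22
Reactants: 34 seco C9 acetate
Product: 35 seco C11-methyl enone (C11 methyl cis to C9; 12-ketone, 13-ene)
Conditions: [(Ph3P)CuH]6, H2O, benzene–THF, 20 °C
Reagents that add atoms: none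
Why: Stryker conjugate reduction, in which copper hydride should add to the unhindered exocyclic methylene C20 and not to neopentyl C14 or the esters, and water protonates the copper enolate at C11 from the face anti to the C9 branch on C10, leaving the new methyl cis to C9 (kinetic protonation).

Step 23
Reactants: 35 seco C11-methyl enone
Product: 36 seco 12-epi alcohol (C12–OH cis to the C11 methyl)
Conditions: NaBH4, CeCl3·7H2O, MeOH, −78 °C
Reagents that add atoms: none
Why: Luche 1,2-reduction of the enone, in which hydride should reach C12 from the face opposite the C11 methyl, the C9 branch and the C1 methyl, giving the alcohol cis to the C11 methyl without epimerising C11.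

Step 24
Reactants: 36 seco 12-epi alcohol
Product: 37 seco butyrate (C12 butyrate trans to the C11 methyl; 2,9-diacetate, 8-O-TES)
Conditions: butanoic acid, PPh3, DIAD, toluene, 0→20 °C
Reagents that add atoms: butanoic acid CCCC(=O)O
Why: Mitsunobu esterification inverts C12 and installs the butyrate with the configuration of the target, while SN2′ attack at neopentyl C14 is disfavoured.

Step 25
Reactants: 37 seco butyrate
Product: 38 8-O-triethylsilyl ether of the target
Conditions: Grubbs second-generation catalyst (15 mol %), toluene (1 mM), 80 °C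
Reagents that add atoms: none
Why: Ring-closing metathesis, in which the carbene formed at the C6 vinyl group closes on the 1,1-disubstituted C5 alkene with loss of ethylene, and the ten-membered ring should accept only the Z trisubstituted olefin, as in metathesis routes to fused cyclodecenes.

Step 26
Reactants: 38 8-O-triethylsilyl ether of the target
Product: 39 CNP0211702.1
Conditions: HF·pyridine, pyridine–THF, 0→20 °C
Reagents that add atoms: none
Why: Buffered fluoride cleavage of the tertiary silyl ether frees O8 and should leave the three esters and the lactone untouched.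

**Compound list**

1 | D-isoascorbic acid (D-erythorbic acid) | C([C@H]([C@@H]1C(=C(C(=O)O1)O)O)O)O | starting material
2 | 2,2-dimethoxypropane | COC(C)(C)OC | starting material
3 | 5,6-O-isopropylidene-D-isoascorbic acid | C1[C@H]([C@@H]2C(=C(C(=O)O2)O)O)OC(C)(C)O1 | intermediate
4 | potassium 3,4-O-isopropylidene-D-erythronate | C1OC(C)(C)O[C@H]1[C@H](C(=O)[O-])O.[K+] | intermediate
5 | methyl 3,4-O-isopropylidene-D-erythronate (2R,3R) | C1OC(C)(C)O[C@H]1[C@H](C(=O)OC)O | intermediate
6 | bromoacetyl bromide | BrCC(Br)=O | starting material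
7 | methyl 2-O-(bromoacetyl)-3,4-O-isopropylidene-D-erythronate | C1OC(C)(C)O[C@H]1[C@H](C(=O)OC)OC(=O)CBr | intermediate
8 | methyl 2-O-(diazoacetyl)-3,4-O-isopropylidene-D-erythronate | C1OC(C)(C)O[C@H]1[C@H](C(=O)OC)OC(=O)C=[N+]=[N-] | intermediate
9 | methyl 2,2-dimethyl-8-oxo-1,3,7-trioxaspiro[4.4]nonane-6-carboxylate (O8 cis to the ester on the lactone) | C1OC(C)(C)O[C@]12CC(=O)O[C@H]2C(=O)OC | intermediate
10 | 6-(hydroxymethyl)-2,2-dimethyl-1,3,7-trioxaspiro[4.4]nonan-8-one | C1OC(C)(C)O[C@]12CC(=O)O[C@H]2CO | intermediate
11 | 2,2-dimethyl-8-oxo-1,3,7-trioxaspiro[4.4]nonane-6-carbaldehyde | C1OC(C)(C)O[C@]12CC(=O)O[C@H]2C=O | intermediate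
12 | 2,2-dimethyl-6-vinyl-1,3,7-trioxaspiro[4.4]nonan-8-one | C1OC(C)(C)O[C@]12CC(=O)O[C@H]2C=C | intermediate
13 | lithium enolate of 12 | C1OC(C)(C)O[C@]12C=C([O-])O[C@H]2C=C.[Li+] | intermediate
14 | 2,2,9-trimethyl-6-vinyl-1,3,7-trioxaspiro[4.4]nonan-8-one, 9-methyl trans to vinyl and O8 (17-epi) | C1OC(C)(C)O[C@]12[C@H](C)C(=O)O[C@H]2C=C | intermediate
15 | lithium enolate of 14 | C1OC(C)(C)O[C@]12C(C)=C([O-])O[C@H]2C=C.[Li+] | intermediate
16 | 2,2,9-trimethyl-6-vinyl-1,3,7-trioxaspiro[4.4]nonan-8-one, 9-methyl cis to vinyl and O8 | C1OC(C)(C)O[C@]12[C@@H](C)C(=O)O[C@H]2C=C | intermediate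
17 | 4-hydroxy-4-(hydroxymethyl)-3-methyl-5-vinyldihydrofuran-2(3H)-one (3-methyl, 4-OH, 5-vinyl cis) | OC[C@@]1(O)[C@H](C=C)OC(=O)[C@@H]1C | intermediate
18 | bis(triethylsilyl) ether of 17 | CC[Si](CC)(CC)OC[C@@]1(O[Si](CC)(CC)CC)[C@H](C=C)OC(=O)[C@@H]1C | intermediate
19 | 4-methyl-5-oxo-3-(triethylsilyloxy)-2-vinyltetrahydrofuran-3-carbaldehyde (methyl, OTES, vinyl cis) | O=C[C@@]1(O[Si](CC)(CC)CC)[C@H](C=C)OC(=O)[C@@H]1C | intermediate
20 | (E)-3-(tert-butyldimethylsilyloxy)-N,N-dimethylbuta-1,3-dien-1-amine | CN(C)/C=C/C(=C)O[Si](C)(C)C(C)(C)C | starting material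
21 | methacrolein | CC(=C)C=O | starting material
22 | endo cycloadduct: 4-(tert-butyldimethylsilyloxy)-2-(dimethylamino)-1-methylcyclohex-3-ene-1-carbaldehyde (CHO cis to NMe2) | CC(C)(C)[Si](C)(C)OC1=C[C@@H](N(C)C)[C@@](C)(C=O)CC1 | intermediate
23 | (S)-1-methyl-4-oxocyclohex-2-ene-1-carbaldehyde | O=C1CC[C@](C)(C=O)C=C1 | intermediate
24 | 4-bromo-2-methylbut-1-ene | C=C(C)CCBr | starting material
25 | 3-methylbut-3-enylmagnesium bromide | C=C(C)CC[Mg]Br | intermediate
26 | bis(3-methylbut-3-enyl)zinc | C=C(C)CC[Zn]CCC(C)=C | intermediate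
27 | (S)-4-[(R)-1-hydroxy-4-methylpent-4-enyl]-4-methylcyclohex-2-enone | O=C1CC[C@](C)([C@H](O)CCC(C)=C)C=C1 | intermediate
28 | (R)-4-methyl-1-[(S)-1-methyl-4-oxocyclohex-2-enyl]pent-4-enyl acetate | O=C1CC[C@](C)([C@H](OC(C)=O)CCC(C)=C)C=C1 | intermediate
29 | (R)-1-[(S)-3-(hydroxymethyl)-1-methyl-4-oxocyclohex-2-enyl]-4-methylpent-4-enyl acetate | O=C1CC[C@](C)([C@H](OC(C)=O)CCC(C)=C)C=C1CO | intermediate
30 | bis(trimethylsilyl) dienol ether of 29 | C[Si](C)(C)OC1=CC[C@](C)([C@H](OC(C)=O)CCC(C)=C)C=C1CO[Si](C)(C)C | intermediate
31 | 1-[3-(hydroxymethyl)-1-methyl-4-oxocyclohexa-2,5-dienyl]-4-methylpent-4-enyl acetate (C1, C2 as in 27) | O=C1C=C[C@](C)([C@H](OC(C)=O)CCC(C)=C)C=C1CO | intermediate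
32 | 1-[3-(bromomethyl)-1-methyl-4-oxocyclohexa-2,5-dienyl]-4-methylpent-4-enyl acetate (C1, C2 as in 27) | O=C1C=C[C@](C)([C@H](OC(C)=O)CCC(C)=C)C=C1CBr | intermediate
33 | 5,6-seco-briarane: C9 alcohol, 11(20)-methylene, 12-ketone, 13-ene, 2-acetate, 8-O-TES, 19,7-olide | O=C1C=C[C@](C)([C@H](OC(C)=O)CCC(C)=C)[C@@H]([C@@H](O)[C@@]2(O[Si](CC)(CC)CC)[C@H](C=C)OC(=O)[C@@H]2C)C1=C | intermediate
34 | 33 as its C9 acetate | O=C1C=C[C@](C)([C@H](OC(C)=O)CCC(C)=C)[C@@H]([C@@H](OC(C)=O)[C@@]2(O[Si](CC)(CC)CC)[C@H](C=C)OC(=O)[C@@H]2C)C1=C | intermediate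
35 | seco C11-methyl enone (C11 methyl cis to C9) | O=C1C=C[C@](C)([C@H](OC(C)=O)CCC(C)=C)[C@@H]([C@@H](OC(C)=O)[C@@]2(O[Si](CC)(CC)CC)[C@H](C=C)OC(=O)[C@@H]2C)[C@H]1C | intermediate
36 | seco 12-epi alcohol (C12–OH cis to C11 methyl) | O[C@H]1C=C[C@](C)([C@H](OC(C)=O)CCC(C)=C)[C@@H]([C@@H](OC(C)=O)[C@@]2(O[Si](CC)(CC)CC)[C@H](C=C)OC(=O)[C@@H]2C)[C@H]1C | intermediate
37 | seco butyrate (C12 butyrate trans to C11 methyl) | CCCC(=O)O[C@@H]1C=C[C@](C)([C@H](OC(C)=O)CCC(C)=C)[C@@H]([C@@H](OC(C)=O)[C@@]2(O[Si](CC)(CC)CC)[C@H](C=C)OC(=O)[C@@H]2C)[C@H]1C | intermediate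
38 | 8-O-triethylsilyl ether of the target | CCCC(=O)O[C@@H]1C=C[C@@]2(C)[C@H]([C@H]1C)[C@@H](OC(C)=O)[C@@]1(O[Si](CC)(CC)CC)[C@H](/C=C(/C)CC[C@H]2OC(C)=O)OC(=O)[C@@H]1C | intermediate
39 | CNP0211702.1 | CCCC(=O)O[C@@H]1C=C[C@@]2(C)[C@H]([C@H]1C)[C@@H](OC(C)=O)[C@@]1(O)[C@H](/C=C(/C)CC[C@H]2OC(C)=O)OC(=O)[C@@H]1C | target

**Step count and risk**

Total: 26 steps. Longest linear sequence: 20 steps (steps 1–13, then 20–26); the dienone 32 takes 6 steps (14–19).

Steps most likely to fail:

1. Step 25, ring-closing metathesis. What may go wrong: the carbene formed at the C6 vinyl group reacts with a second molecule faster than it closes on the hindered C5 alkene, because the ring must form trans-fused to both the lactone and the cyclohexene, so oligomers form. Fallback: the ring is closed before C11 and C12 are set. Setting out from 34, metathesis at high dilution is run while C11 and C12 are still trigonal, which flattens the six-membered ring and changes the angle between the C2 and C9 arms; the electron-poor exocyclic methylene is a poor metathesis partner. This gives the macrocyclic α-methylene enone F1. Copper hydride reduction with protonation anti to C9 gives the macrocyclic C11-methyl enone F2, Luche reduction gives the macrocyclic 12-epi alcohol F3, and Mitsunobu esterification with butanoic acid returns to 38.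

2. Step 20, chromium allylation. What may go wrong: bond formation at the unhindered CH2 terminus (C20) in place of the congested C10, or reduction of the dienone by chromium(II). Fallback: an isolated allylboronate, which can react only through a closed six-membered transition state at its γ-carbon. Setting out from 32, palladium-catalysed borylation with bis(pinacolato)diboron gives the allylboronate F4. Its Sc(OTf)3-catalysed allylboration of aldehyde 19, in the manner of 2-alkoxycarbonyl allylboronates, returns to 33 after work-up with the same anti relation.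

3. Step 5, C–H insertion. What may go wrong: the C8–H bond is deactivated by the vicinal C6 ester, so carbene dimerisation and capture of the carbenoid by a dioxolane oxygen compete with insertion. Fallback: an acceptor–acceptor carbenoid, which does not dimerise and is known to insert 1,5 into oxygen-activated C–H bonds under rhodium carboxylate catalysis. Setting out from 5, acylation with methyl malonyl chloride and pyridine gives the mixed malonate F5. Diazo transfer with p-acetamidobenzenesulfonyl azide and Et3N gives the diazomalonate F6, and Rh2(OAc)4 in refluxing benzene gives the α-methoxycarbonyl spiro lactone F7. Krapcho dealkoxycarbonylation (LiCl, wet DMSO, 130 °C) removes the extra ester and returns to 9.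

**Further compounds**

F1 | step 25 | macrocyclic α-methylene enone (11(20)-ene, 12-ketone, 2,9-diacetate, 8-O-TES) | O=C1C=C[C@@]2(C)[C@H](C1=C)[C@@H](OC(C)=O)[C@@]1(O[Si](CC)(CC)CC)[C@H](/C=C(/C)CC[C@H]2OC(C)=O)OC(=O)[C@@H]1C
F2 | step 25 | macrocyclic C11-methyl enone (12-ketone, 8-O-TES) | O=C1C=C[C@@]2(C)[C@H]([C@H]1C)[C@@H](OC(C)=O)[C@@]1(O[Si](CC)(CC)CC)[C@H](/C=C(/C)CC[C@H]2OC(C)=O)OC(=O)[C@@H]1C
F3 | step 25 | macrocyclic 12-epi alcohol (8-O-TES) | O[C@H]1C=C[C@@]2(C)[C@H]([C@H]1C)[C@@H](OC(C)=O)[C@@]1(O[Si](CC)(CC)CC)[C@H](/C=C(/C)CC[C@H]2OC(C)=O)OC(=O)[C@@H]1C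
F4 | step 20 | allylboronate: 32 with CH2Bpin in place of CH2Br | O=C1C=C[C@](C)([C@H](OC(C)=O)CCC(C)=C)C=C1CB1OC(C)(C)C(C)(C)O1
F5 | step 5 | mixed malonate: methyl 2-O-(methoxycarbonylacetyl)-3,4-O-isopropylidene-D-erythronate | C1OC(C)(C)O[C@H]1[C@H](C(=O)OC)OC(=O)CC(=O)OC
F6 | step 5 | diazomalonate of F5 | C1OC(C)(C)O[C@H]1[C@H](C(=O)OC)OC(=O)C(=[N+]=[N-])C(=O)OC
F7 | step 5 | α-methoxycarbonyl spiro lactone (9 with CO2Me on C17, C17 epimers) | C1OC(C)(C)O[C@]12C(C(=O)OC)C(=O)O[C@H]2C(=O)OC
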